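**Retrosynthetic overview**
- The route rests on ring B, a 2,5-dialkylresorcinol mono-methyl ether: C4' (the CH2 bridge to ring C) lies between the oxygenated carbons C3' (OH) and C5' (OMe), and C1' (the CH2CH2 chain to ring A) is para to C4'. C3' and C5' are equivalent by the local symmetry of ring B until one oxygen is methylated.
- Ring B is disconnected at C3'–C4', C5'–C6' and C2'–C3' into a 3-(arylethyl)cyclobutenone (C1', C2', C3', C6' with ring A) and a triisopropylsilyl ynol ether (C4', C5' with the ring C–D benzyl group): a cyclobutenone/ynol ether benzannulation.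
- Cyclobutenone: O-benzylvanillyl alcohol, benzylic bromide, propargylation to the 4-arylbut-1-yne, dichloroketene [2+2], dechlorination.
- Ynol ether: methyl orsellinate, 4-O-benzyl/2-O-methyl, lateral lithiation and benzylation (ring C–D bibenzyl), ester to CH2Cl, propargyl arene, acetylide oxidation to the ynolate, O-silylation.
- Rings A, C and D are bought as arenes; ring B is the only ring built and is formed last, followed by O-methylation, desilylation and hydrogenolysis.

Key step: step 13

Remark: the target has no stereocentre and no other stereogenic element, so it is achiral and the requirement "single enantiomer" is met by the constitution alone. The one transient stereocentre (in the [2+2] adduct of the key step) is racemic and is erased within the same step.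

**Route**

Step 1
Reactants: 1 (4-benzyloxy-3-methoxyphenyl)methanol
Product: 2 4-benzyloxy-3-methoxybenzyl bromide
Conditions: PBr3 (0.4 equiv), Et2O, 0 °C
Reagents that add atoms: phosphorus tribromide, BrP(Br)Br
Why: Bromination of an electron-rich benzylic alcohol through its phosphite ester (SN2 by bromide) is standard and should leave the aryl benzyl and methyl ethers untouched.

Step 2
Reactants: 2 4-benzyloxy-3-methoxybenzyl bromide
Product: 3 [4-(4-benzyloxy-3-methoxyphenyl)but-1-yn-1-yl]trimethylsilane
Conditions: 1-(trimethylsilyl)propyne, n-BuLi, THF, −78 °C; then 2, −78 to 0 °C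
Reagents that add atoms: 1-(trimethylsilyl)propyne, CC#C[Si](C)(C)C
Why: Propargylic lithiation of 1-(trimethylsilyl)propyne followed by SN2 alkylation of the reactive benzylic bromide (propargylation with a silyl-blocked propargyl anion) should give the homopropargyl arene, the silyl group steering attack to the propargylic carbon.

Step 3
Reactants: 3 [4-(4-benzyloxy-3-methoxyphenyl)but-1-yn-1-yl]trimethylsilane
Product: 4 1-benzyloxy-4-(but-3-yn-1-yl)-2-methoxybenzene
Conditions: K2CO3 (cat.), MeOH–THF, rt
Reagents that add atoms: none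
Why: Base-catalysed methanolysis of the alkynyl C–Si bond (protiodesilylation) should free the terminal alkyne without touching any other group.

Step 4
Reactants: 4 1-benzyloxy-4-(but-3-yn-1-yl)-2-methoxybenzene
Product: 5 3-[2-(4-benzyloxy-3-methoxyphenyl)ethyl]-4,4-dichlorocyclobut-2-en-1-one
Conditions: Cl3CCOCl, Zn(Cu), Et2O–DME, rt, slow addition
Reagents that add atoms: trichloroacetyl chloride, ClC(Cl)(Cl)C(Cl)=O
Why: Dichloroketene made in the flask should add [2+2] to the terminal alkyne with its carbonyl carbon at the unsubstituted alkyne carbon, the established entry to 3-substituted 4,4-dichlorocyclobutenones, while DME ties up ZnCl2 so that the aryl ethers are not attacked.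

Step 5
Reactants: 5 3-[2-(4-benzyloxy-3-methoxyphenyl)ethyl]-4,4-dichlorocyclobut-2-en-1-one
Product: 6 3-[2-(4-benzyloxy-3-methoxyphenyl)ethyl]cyclobut-2-en-1-one
Conditions: Zn dust, AcOH, TMEDA, EtOH, 0 °C to rt
Reagents that add atoms: none
Why: Zinc reductive dechlorination of the α,α-dichloroketone (zinc enolate, then protonation) under the AcOH/TMEDA buffer should give the 3-substituted cyclobutenone without over-reduction or migration of the double bond.

Step 6
Reactants: 7 methyl orsellinate (methyl 2,4-dihydroxy-6-methylbenzoate)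
Product: 8 methyl 4-benzyloxy-2-hydroxy-6-methylbenzoate
Conditions: BnBr (1.05 equiv), K2CO3, acetone, reflux
Reagents that add atoms: benzyl bromide, BrCc1ccccc1
Why: Williamson etherification should be selective for the 4-OH, because the 2-OH is held in a hydrogen bond to the ester carbonyl and is much less nucleophilic.

Step 7
Reactants: 8 methyl 4-benzyloxy-2-hydroxy-6-methylbenzoate
Product: 9 methyl 4-benzyloxy-2-methoxy-6-methylbenzoate
Conditions: MeI, K2CO3, DMF, 50 °C
Reagents that add atoms: iodomethane, CI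
Why: Williamson methylation under more forcing conditions in a dipolar aprotic solvent should alkylate the chelated 2-OH, the only acidic site left.

Step 8
Reactants: 9 methyl 4-benzyloxy-2-methoxy-6-methylbenzoate; 10 3-benzyloxybenzyl bromide
Product: 12 methyl 4-benzyloxy-2-[2-(3-benzyloxyphenyl)ethyl]-6-methoxybenzoate, via laterally lithiated toluate 11 (not isolated)
Conditions: LDA, THF, −78 °C; then 10, −78 °C to rt
Reagents that add atoms: none
Why: Lateral (benzylic) lithiation of the ortho-toluate gives an ester-conjugated benzylic anion that should be alkylated by the benzylic bromide to form the ring C–D bibenzyl, the low temperature holding back self-condensation with the hindered ester.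

Step 9
Reactants: 12 methyl 4-benzyloxy-2-[2-(3-benzyloxyphenyl)ethyl]-6-methoxybenzoate
Product: 13 {4-benzyloxy-2-[2-(3-benzyloxyphenyl)ethyl]-6-methoxyphenyl}methanol
Conditions: LiAlH4, THF, 0 °C to rt
Reagents that add atoms: none
Why: Hydride reduction of the ester to the primary benzylic alcohol is reliable even for a 2,6-disubstituted benzoate and does not touch the aryl ethers.

Step 10
Reactants: 13 {4-benzyloxy-2-[2-(3-benzyloxyphenyl)ethyl]-6-methoxyphenyl}methanol
Product: 14 5-benzyloxy-1-[2-(3-benzyloxyphenyl)ethyl]-2-(chloromethyl)-3-methoxybenzene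
Conditions: SOCl2, pyridine, CH2Cl2, −10 to 0 °C; used at once without chromatography
Reagents that add atoms: thionyl chloride, O=S(Cl)Cl
Why: Chlorination through the chlorosulfite is fast for a 2,4-dialkoxybenzylic alcohol, and pyridine removes HCl so that the benzyl ethers and the acid-labile product should survive.

Step 11
Reactants: 14 5-benzyloxy-1-[2-(3-benzyloxyphenyl)ethyl]-2-(chloromethyl)-3-methoxybenzene
Product: 15 5-benzyloxy-1-[2-(3-benzyloxyphenyl)ethyl]-3-methoxy-2-(prop-2-yn-1-yl)benzene
Conditions: HC≡CMgBr (3 equiv), CuCl (10 mol%), THF, 0 to 40 °C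
Reagents that add atoms: ethynylmagnesium bromide, C#C[Mg]Br
Why: Copper-catalysed coupling of an alkynyl Grignard reagent with a benzylic halide is a known route to 3-arylprop-1-ynes, and the excess of ethynyl reagent should suppress a second alkylation.

Step 12
Reactants: 15 5-benzyloxy-1-[2-(3-benzyloxyphenyl)ethyl]-3-methoxy-2-(prop-2-yn-1-yl)benzene
Product: 18 [(3-{4-benzyloxy-2-[2-(3-benzyloxyphenyl)ethyl]-6-methoxyphenyl}prop-1-yn-1-yl)oxy]triisopropylsilane, via lithium acetylide 16 (not isolated), via lithium ynolate 17 (not isolated)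
Conditions: n-BuLi (1.0 equiv), THF, −78 °C; LiOOt-Bu (from t-BuOOH, LiHMDS), −78 to 0 °C; TIPSOTf, −78 to 0 °C
Reagents that add atoms: tert-butyl hydroperoxide, CC(C)(C)OO; triisopropylsilyl trifluoromethanesulfonate, CC(C)[Si](C(C)C)(C(C)C)OS(=O)(=O)C(F)(F)F
Why: Electrophilic oxygen transfer from lithium tert-butyl peroxide to the lithium acetylide (acetylide-to-ynolate oxidation) gives the ynolate, which the bulky silyl triflate should silylate on oxygen to give the siloxyalkyne, with exactly one equivalent of base used so that only the acetylenic C–H is removed.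

Step 13
Reactants: 6 3-[2-(4-benzyloxy-3-methoxyphenyl)ethyl]cyclobut-2-en-1-one; 18 [(3-{4-benzyloxy-2-[2-(3-benzyloxyphenyl)ethyl]-6-methoxyphenyl}prop-1-yn-1-yl)oxy]triisopropylsilane
Product: 23 2-({4-benzyloxy-2-[2-(3-benzyloxyphenyl)ethyl]-6-methoxyphenyl}methyl)-5-[2-(4-benzyloxy-3-methoxyphenyl)ethyl]-3-(triisopropylsilyloxy)phenol, via vinylketene 19 (not isolated), via 4-vinylcyclobutenone 20 (not isolated), via dienylketene 21 (not isolated), via cyclohexadienone 22 (not isolated)
Conditions: toluene, 80 °C then 110 °C, sealed tube, Ar (18 in slight excess)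
Reagents that add atoms: none
Why: Thermal conrotatory four-electron opening of cyclobutenone 6 gives vinylketene 19, whose ketene C=C adds [2+2] to the electron-rich triple bond of 18 to give 4-vinylcyclobutenone 20; a second four-electron opening gives dienylketene 21, which closes ring B by a thermal disrotatory six-electron electrocyclisation (C2'–C3') to cyclohexadienone 22 and tautomerises to phenol 23. This is the Danheiser benzannulation of a cyclobutenone with a siloxyalkyne, known to give 2,5-disubstituted resorcinol monosilyl ethers. The [2+2] event forms C3'–C4' and C5'–C6', ring B is the only ring closed (six-membered, by 6π electrocyclisation of the dienylketene), and no stereocentre remains, since the one in 20 is destroyed on ring opening. The selectivity needed is regiochemical: the electrophilic ketene carbonyl carbon must bond to the nucleophilic carbon of the ynol ether that carries the ring-C benzyl group, which the oxygen-polarised triple bond secures and which places the bridge CH2 between the two oxygenated carbons with the arylethyl chain para to it. Ring opening of 20 is reversible, so both geometrical isomers of the dienylketene should drain through the one that can cyclise, and the slight excess of 18 keeps the free vinylketene concentration low so that acylation of the new phenol stays minor.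

Step 14
Reactants: 23 2-({4-benzyloxy-2-[2-(3-benzyloxyphenyl)ethyl]-6-methoxyphenyl}methyl)-5-[2-(4-benzyloxy-3-methoxyphenyl)ethyl]-3-(triisopropylsilyloxy)phenol
Product: 24 (2-({4-benzyloxy-2-[2-(3-benzyloxyphenyl)ethyl]-6-methoxyphenyl}methyl)-5-[2-(4-benzyloxy-3-methoxyphenyl)ethyl]-3-methoxyphenoxy)triisopropylsilane
Conditions: MeI, K2CO3 (anhydrous), acetone, 50 °C
Reagents that add atoms: iodomethane, CI
Why: Williamson methylation of the only free phenol fixes the differentiation of the two ring-B oxygens, which are equivalent by the local symmetry of ring B so that either assignment gives the same mono-methyl ether, and anhydrous carbonate should leave the aryl triisopropylsilyl ether intact.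

Step 15
Reactants: 24 (2-({4-benzyloxy-2-[2-(3-benzyloxyphenyl)ethyl]-6-methoxyphenyl}methyl)-5-[2-(4-benzyloxy-3-methoxyphenyl)ethyl]-3-methoxyphenoxy)triisopropylsilane
Product: 25 2-({4-benzyloxy-2-[2-(3-benzyloxyphenyl)ethyl]-6-methoxyphenyl}methyl)-5-[2-(4-benzyloxy-3-methoxyphenyl)ethyl]-3-methoxyphenol
Conditions: TBAF, AcOH (1:1), THF, 0 °C to rt
Reagents that add atoms: none
Why: Fluoride cleaves the aryl Si–O bond readily, and the acetic acid buffer protonates the phenoxide as it forms so that the electron-rich phenol is not exposed to base and air.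

Step 16
Reactants: 25 2-({4-benzyloxy-2-[2-(3-benzyloxyphenyl)ethyl]-6-methoxyphenyl}methyl)-5-[2-(4-benzyloxy-3-methoxyphenyl)ethyl]-3-methoxyphenol
Product: 26 2-({4-hydroxy-2-[2-(3-hydroxyphenyl)ethyl]-6-methoxyphenyl}methyl)-5-[2-(4-hydroxy-3-methoxyphenyl)ethyl]-3-methoxyphenol (target CNP0078999.0)
Conditions: H2 (1 atm), 10% Pd/C, EtOAc–MeOH, rt
Reagents that add atoms: none
Why: Palladium-catalysed hydrogenolysis should remove the three benzyl aryl ethers, while the aryl methyl ethers, the diarylmethane bridge and the two bibenzyl links are inert under these conditions.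

**Compound list**
1 | (4-benzyloxy-3-methoxyphenyl)methanol | COc1cc(CO)ccc1OCc1ccccc1 | starting material
2 | 4-benzyloxy-3-methoxybenzyl bromide | COc1cc(CBr)ccc1OCc1ccccc1 | intermediate
3 | [4-(4-benzyloxy-3-methoxyphenyl)but-1-yn-1-yl]trimethylsilane | COc1cc(CCC#C[Si](C)(C)C)ccc1OCc1ccccc1 | intermediate
4 | 1-benzyloxy-4-(but-3-yn-1-yl)-2-methoxybenzene | COc1cc(CCC#C)ccc1OCc1ccccc1 | intermediate
5 | 3-[2-(4-benzyloxy-3-methoxyphenyl)ethyl]-4,4-dichlorocyclobut-2-en-1-one | O=C1C=C(CCc2ccc(OCc3ccccc3)c(OC)c2)C1(Cl)Cl | intermediate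
6 | 3-[2-(4-benzyloxy-3-methoxyphenyl)ethyl]cyclobut-2-en-1-one | O=C1C=C(CCc2ccc(OCc3ccccc3)c(OC)c2)C1 | intermediate
7 | methyl orsellinate (methyl 2,4-dihydroxy-6-methylbenzoate) | COC(=O)c1c(C)cc(O)cc1O | starting material
8 | methyl 4-benzyloxy-2-hydroxy-6-methylbenzoate | COC(=O)c1c(C)cc(OCc2ccccc2)cc1O | intermediate
9 | methyl 4-benzyloxy-2-methoxy-6-methylbenzoate | COC(=O)c1c(C)cc(OCc2ccccc2)cc1OC | intermediate
10 | 3-benzyloxybenzyl bromide | BrCc1cccc(OCc2ccccc2)c1 | starting material
11 | methyl 4-benzyloxy-2-(lithiomethyl)-6-methoxybenzoate (laterally lithiated toluate, not isolated) | COC(=O)c1c(C[Li])cc(OCc2ccccc2)cc1OC | intermediate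
12 | methyl 4-benzyloxy-2-[2-(3-benzyloxyphenyl)ethyl]-6-methoxybenzoate | COC(=O)c1c(CCc2cccc(OCc3ccccc3)c2)cc(OCc2ccccc2)cc1OC | intermediate
13 | {4-benzyloxy-2-[2-(3-benzyloxyphenyl)ethyl]-6-methoxyphenyl}methanol | OCc1c(CCc2cccc(OCc3ccccc3)c2)cc(OCc2ccccc2)cc1OC | intermediate
14 | 5-benzyloxy-1-[2-(3-benzyloxyphenyl)ethyl]-2-(chloromethyl)-3-methoxybenzene | ClCc1c(CCc2cccc(OCc3ccccc3)c2)cc(OCc2ccccc2)cc1OC | intermediate
15 | 5-benzyloxy-1-[2-(3-benzyloxyphenyl)ethyl]-3-methoxy-2-(prop-2-yn-1-yl)benzene | C#CCc1c(CCc2cccc(OCc3ccccc3)c2)cc(OCc2ccccc2)cc1OC | intermediate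
16 | lithium acetylide of 15 (not isolated) | [Li]C#CCc1c(CCc2cccc(OCc3ccccc3)c2)cc(OCc2ccccc2)cc1OC | intermediate
17 | lithium 3-{4-benzyloxy-2-[2-(3-benzyloxyphenyl)ethyl]-6-methoxyphenyl}prop-1-yn-1-olate (ynolate, not isolated) | [Li]OC#CCc1c(CCc2cccc(OCc3ccccc3)c2)cc(OCc2ccccc2)cc1OC | intermediate
18 | [(3-{4-benzyloxy-2-[2-(3-benzyloxyphenyl)ethyl]-6-methoxyphenyl}prop-1-yn-1-yl)oxy]triisopropylsilane | CC(C)[Si](OC#CCc1c(CCc2cccc(OCc3ccccc3)c2)cc(OCc2ccccc2)cc1OC)(C(C)C)C(C)C | intermediate
19 | 5-(4-benzyloxy-3-methoxyphenyl)-3-methylidenepent-1-en-1-one (vinylketene, not isolated) | O=C=CC(=C)CCc1ccc(OCc2ccccc2)c(OC)c1 | intermediate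
20 | 4-[4-(4-benzyloxy-3-methoxyphenyl)but-1-en-2-yl]-2-({4-benzyloxy-2-[2-(3-benzyloxyphenyl)ethyl]-6-methoxyphenyl}methyl)-3-(triisopropylsilyloxy)cyclobut-2-en-1-one (racemic, not isolated) | O=C1C(Cc2c(CCc3cccc(OCc4ccccc4)c3)cc(OCc3ccccc3)cc2OC)=C(O[Si](C(C)C)(C(C)C)C(C)C)C1C(=C)CCc1ccc(OCc2ccccc2)c(OC)c1 | intermediate
21 | dienylketene from ring opening of 20, ketene and vinyl groups cis on the central C=C (not isolated) | O=C=C(Cc1c(CCc2cccc(OCc3ccccc3)c2)cc(OCc2ccccc2)cc1OC)/C(O[Si](C(C)C)(C(C)C)C(C)C)=C\C(=C)CCc1ccc(OCc2ccccc2)c(OC)c1 | intermediate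
22 | 5-[2-(4-benzyloxy-3-methoxyphenyl)ethyl]-2-({4-benzyloxy-2-[2-(3-benzyloxyphenyl)ethyl]-6-methoxyphenyl}methyl)-3-(triisopropylsilyloxy)cyclohexa-2,4-dien-1-one (not isolated) | O=C1CC(CCc2ccc(OCc3ccccc3)c(OC)c2)=CC(O[Si](C(C)C)(C(C)C)C(C)C)=C1Cc1c(CCc2cccc(OCc3ccccc3)c2)cc(OCc2ccccc2)cc1OC | intermediate
23 | 2-({4-benzyloxy-2-[2-(3-benzyloxyphenyl)ethyl]-6-methoxyphenyl}methyl)-5-[2-(4-benzyloxy-3-methoxyphenyl)ethyl]-3-(triisopropylsilyloxy)phenol | COc1cc(CCc2cc(O)c(Cc3c(CCc4cccc(OCc5ccccc5)c4)cc(OCc4ccccc4)cc3OC)c(O[Si](C(C)C)(C(C)C)C(C)C)c2)ccc1OCc1ccccc1 | intermediate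
24 | (2-({4-benzyloxy-2-[2-(3-benzyloxyphenyl)ethyl]-6-methoxyphenyl}methyl)-5-[2-(4-benzyloxy-3-methoxyphenyl)ethyl]-3-methoxyphenoxy)triisopropylsilane | COc1cc(CCc2cc(OC)c(Cc3c(CCc4cccc(OCc5ccccc5)c4)cc(OCc4ccccc4)cc3OC)c(O[Si](C(C)C)(C(C)C)C(C)C)c2)ccc1OCc1ccccc1 | intermediate
25 | 2-({4-benzyloxy-2-[2-(3-benzyloxyphenyl)ethyl]-6-methoxyphenyl}methyl)-5-[2-(4-benzyloxy-3-methoxyphenyl)ethyl]-3-methoxyphenol | COc1cc(CCc2cc(OC)c(Cc3c(CCc4cccc(OCc5ccccc5)c4)cc(OCc4ccccc4)cc3OC)c(O)c2)ccc1OCc1ccccc1 | intermediate
26 | 2-({4-hydroxy-2-[2-(3-hydroxyphenyl)ethyl]-6-methoxyphenyl}methyl)-5-[2-(4-hydroxy-3-methoxyphenyl)ethyl]-3-methoxyphenol (achiral) | COc1cc(CCc2cc(O)c(Cc3c(CCc4cccc(O)c4)cc(O)cc3OC)c(OC)c2)ccc1O | target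

**Totals**
Total step count: 16.
Longest linear sequence: 11 steps (steps 6–12 from methyl orsellinate, then steps 13–16). The ring A branch (steps 1–5) joins at step 13.

**Steps most likely to fail**

1. Step 13 (benzannulation). Capture of the vinylketene by the sterically loaded silyl ynol ether may be slower than self-condensation of the ketene and acylation of the phenol as it forms, and the siloxyalkyne may degrade thermally before it is consumed. The fallback changes the ketenophile class and the endgame. It sets out from chloride 14 and cyclobutenone 6. Sodium methoxyacetylide (from chloroacetaldehyde dimethyl acetal and NaNH2 in liquid NH3, the ammonia then replaced by THF–DMPU) is alkylated with 14 and should give the methyl ynol ether 5-benzyloxy-1-[2-(3-benzyloxyphenyl)ethyl]-3-methoxy-2-(3-methoxyprop-2-yn-1-yl)benzene F1. Heating F1 with 6 in toluene at 80 °C (alkoxyalkyne version of the same annulation) should give the ring-B phenol with the methyl ether already in place. Because the oxygen differentiation is then a permanent methyl ether, any aryl ester by-product could be cleaved with K2CO3/MeOH without loss. The fallback comes back to the route at 25 and makes compounds 15–18, 23 and 24 unnecessary.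

2. Step 12 (ynolate formation and silylation). Deprotonation at the doubly activated benzylic–propargylic CH2 (with isomerisation to allene or internal alkyne) may compete with clean oxygen transfer to the acetylide, and the siloxyalkyne may hydrolyse during work-up. The fallback reaches the same ynolate by ester homologation and sets out from chloride 14. Palladium-catalysed methoxycarbonylation (CO 1 atm, MeOH, PdCl2(PPh3)2, Et3N) should give methyl {4-benzyloxy-2-[2-(3-benzyloxyphenyl)ethyl]-6-methoxyphenyl}acetate F2. Kowalski homologation conditions (CH2Br2, LiTMP, THF, −78 °C; LiHMDS; then n-BuLi, −78 °C to rt) should convert F2, through the lithium enolate of the derived dibromomethyl ketone F3, into lithium ynolate 17 by bromine–lithium exchange and 1,2-shift of the arylmethyl group. Trapping with TIPSCl should give the siloxyalkyne, and the fallback comes back to the route at 18.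

3. Step 11 (together with the labile chloride of step 10). The electron-rich benzylic chloride may alkylate its own arene rings (Friedel–Crafts oligomerisation), the propargyl product may isomerise to the allene under the basic Grignard conditions, and ethyne may be alkylated twice. The fallback avoids any benzylic halide and sets out from alcohol 13. Oxidation with MnO2 (CH2Cl2, rt) should give 4-benzyloxy-2-[2-(3-benzyloxyphenyl)ethyl]-6-methoxybenzaldehyde F4. Addition of lithium (trimethylsilyl)acetylide (THF, −78 °C) should give the racemic propargylic alcohol 1-{4-benzyloxy-2-[2-(3-benzyloxyphenyl)ethyl]-6-methoxyphenyl}-3-(trimethylsilyl)prop-2-yn-1-ol F5. Ionic deoxygenation (Et3SiH, TFA, CH2Cl2, −20 to 0 °C; hydride capture of the 2,4-dialkoxybenzylic cation at the benzylic carbon) should give (3-{4-benzyloxy-2-[2-(3-benzyloxyphenyl)ethyl]-6-methoxyphenyl}prop-1-yn-1-yl)trimethylsilane F6. Protiodesilylation (K2CO3, MeOH) then comes back to the route at 15.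

**Further compounds**
F1 | step 13 | 5-benzyloxy-1-[2-(3-benzyloxyphenyl)ethyl]-3-methoxy-2-(3-methoxyprop-2-yn-1-yl)benzene | COC#CCc1c(CCc2cccc(OCc3ccccc3)c2)cc(OCc2ccccc2)cc1OC
F2 | step 12 | methyl {4-benzyloxy-2-[2-(3-benzyloxyphenyl)ethyl]-6-methoxyphenyl}acetate | COC(=O)Cc1c(CCc2cccc(OCc3ccccc3)c2)cc(OCc2ccccc2)cc1OC
F3 | step 12 | lithium enolate of 1,1-dibromo-3-{4-benzyloxy-2-[2-(3-benzyloxyphenyl)ethyl]-6-methoxyphenyl}propan-2-one | [Li]OC(=C(Br)Br)Cc1c(CCc2cccc(OCc3ccccc3)c2)cc(OCc2ccccc2)cc1OC
F4 | step 11 | 4-benzyloxy-2-[2-(3-benzyloxyphenyl)ethyl]-6-methoxybenzaldehyde | O=Cc1c(CCc2cccc(OCc3ccccc3)c2)cc(OCc2ccccc2)cc1OC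
F5 | step 11 | 1-{4-benzyloxy-2-[2-(3-benzyloxyphenyl)ethyl]-6-methoxyphenyl}-3-(trimethylsilyl)prop-2-yn-1-ol (racemic) | C[Si](C)(C)C#CC(O)c1c(CCc2cccc(OCc3ccccc3)c2)cc(OCc2ccccc2)cc1OC
F6 | step 11 | (3-{4-benzyloxy-2-[2-(3-benzyloxyphenyl)ethyl]-6-methoxyphenyl}prop-1-yn-1-yl)trimethylsilane | C[Si](C)(C)C#CCc1c(CCc2cccc(OCc3ccccc3)c2)cc(OCc2ccccc2)cc1OC
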